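**Plan**

Numbering: C1 = CH carrying isobutyryl, C2 and C4 = ketones, C3 = O-bearing prenylated carbon, C5 = prenylated quaternary carbon, C6 = CH2, C7 = CH(prenyl), C8 = C(CH3)(4-methylpent-3-enyl), C9 = lactone C=O. Rings: the eight-membered carbocycle C1–C8, bridged by the five-membered lactone O–C3–C4–C5–C9.
Cuts: (a) C1–C2, the bond between a CH flanked by two ketones and the carbonyl carbon on lactone carbon C3; cutting it leaves a cis-3,5-disubstituted furan-2,4-dione with a formyl group on C3 and an α-bromo isopropyl ketone chain on C5. (b) O–C9 together with C9–C1: the lactone is the retro-Claisen product of a cyclohexanone C9/C5/C6/C7/C8/C1 acylated at C1 and C5. (c) C5–C4, C1–acyl, C5–prenyl and C8–homoprenyl, all enolate or cuprate bonds on that ring.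
Forward: the cyclohexenone is made first (Michael addition, aldol condensation) and decorated; the six-membered ring is then opened to the furan-2,4-dione by lactonising retro-Claisen cleavage, and the eight-membered ring closes in the penultimate step.
Stereochemistry: C7 from an amine-catalysed Michael addition; C8 by cuprate addition trans to the C7 prenyl group; C5 by dianion aldol addition trans to that group; C3 from a Sharpless epoxidation in the side-chain aldehyde; C1 by enolisation after the last oxidation.

Key step: step 19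

Remark: C1 of the target lies between two ketones and epimerises through the enol; its 1R configuration is taken to be the more stable one, so no step sets it kinetically.

**Route**

Step 1
Reactants: 1 5-methylhex-4-enal; 2 but-3-en-2-one
Product: 3 (2R)-2-(3-methylbut-2-en-1-yl)-5-oxohexanal
Conditions: (R)-2-[diphenyl(trimethylsilyloxy)methyl]pyrrolidine (5 mol%), ethyl 3,4-dihydroxybenzoate (20 mol%), neat, 4 °C
Reagents that add atoms: none
Why: Enamine-catalysed Michael addition of an aldehyde to an enone: the E-enamine formed from 1 and the R-configured pyrrolidine is attacked by the enone on the face away from the diphenyl(silyloxy)methyl group, which should set the future C7 centre as R.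

Step 2
Reactants: 3 (2R)-2-(3-methylbut-2-en-1-yl)-5-oxohexanal
Product: 5 (4R)-4-(3-methylbut-2-en-1-yl)cyclohex-2-en-1-one, via aldol adduct 4 (not isolated)
Conditions: LiOH, iPrOH, rt
Reagents that add atoms: none
Why: Intramolecular aldol condensation in which only the methyl ketone enolate can reach the aldehyde through a six-membered ring, the mild base leaving the stereocentre, now γ to the new enone, intact.

Step 3
Reactants: 5 (4R)-4-(3-methylbut-2-en-1-yl)cyclohex-2-en-1-one
Product: 6 trimethyl{[(3R,4R)-3-methyl-4-(3-methylbut-2-en-1-yl)cyclohex-1-en-1-yl]oxy}silane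
Conditions: MeMgBr, CuBr·SMe2 (10 mol%), Me3SiCl, THF, −78 °C
Reagents that add atoms: methylmagnesium bromide, C[Mg]Br; chlorotrimethylsilane, C[Si](C)(C)Cl
Why: Copper-catalysed conjugate addition of a Grignard reagent with silyl trapping of the enolate, which places the future C8 methyl group and gives the regiodefined enol ether needed for step 4; the new methyl-bearing centre (trans to prenyl) becomes trigonal again there.

Step 4
Reactants: 6 trimethyl{[(3R,4R)-3-methyl-4-(3-methylbut-2-en-1-yl)cyclohex-1-en-1-yl]oxy}silane
Product: 7 (4R)-3-methyl-4-(3-methylbut-2-en-1-yl)cyclohex-2-en-1-one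
Conditions: Pd(OAc)2 (1.05 equiv), MeCN, rt
Reagents that add atoms: none
Why: Saegusa–Ito oxidation: the palladium enolate formed from the silyl enol ether can eliminate only the hydride on the methyl-bearing carbon, so the enone returns with methyl on its β-carbon and the prenyl-bearing centre untouched.

Step 5
Reactants: 7 (4R)-3-methyl-4-(3-methylbut-2-en-1-yl)cyclohex-2-en-1-one; 8 5-bromo-2-methylpent-2-ene; 10 2-methylpropanal
Product: 11 (3R,4R)-2-(1-hydroxy-2-methylpropyl)-3-methyl-3-(4-methylpent-3-en-1-yl)-4-(3-methylbut-2-en-1-yl)cyclohexan-1-one, via Grignard reagent 9 (not isolated)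
Conditions: 8, Mg, THF, rt; then CuBr·SMe2 (10 mol%), 7, THF, −40 → 0 °C; then 10, −78 °C; aqueous work-up
Reagents that add atoms: none
Why: Tandem copper-catalysed conjugate addition and aldol trapping: the homoprenyl group attacks the β-carbon C8 anti to the pseudo-axial prenyl group on the neighbouring C7, which fixes the quaternary centre with homoprenyl trans and methyl cis to that prenyl group, and the enolate so formed at C1 is captured by isobutyraldehyde (the two further new centres are removed in step 6).

Step 6
Reactants: 11 (3R,4R)-2-(1-hydroxy-2-methylpropyl)-3-methyl-3-(4-methylpent-3-en-1-yl)-4-(3-methylbut-2-en-1-yl)cyclohexan-1-one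
Product: 12 (3R,4R)-3-methyl-3-(4-methylpent-3-en-1-yl)-4-(3-methylbut-2-en-1-yl)-2-(2-methylpropanoyl)cyclohexan-1-one
Conditions: Dess–Martin periodinane, CH2Cl2, rt
Reagents that add atoms: none
Why: Dess–Martin oxidation of a β-hydroxy ketone to the 2-acylcyclohexanone, which from here on blocks C1 as the central carbon of a β-diketone and later serves as the leaving carbon of the ring opening.

Step 7
Reactants: 12 (3R,4R)-3-methyl-3-(4-methylpent-3-en-1-yl)-4-(3-methylbut-2-en-1-yl)-2-(2-methylpropanoyl)cyclohexan-1-one; 13 1-bromo-3-methylbut-2-ene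
Product: 14 (3R,4S)-3-methyl-3-(4-methylpent-3-en-1-yl)-4,6-bis(3-methylbut-2-en-1-yl)-2-(2-methylpropanoyl)cyclohexan-1-one
Conditions: LiN(iPr)2 (2.2 equiv), THF, −78 → 0 °C; then 13, −78 → 0 °C; AcOH
Reagents that add atoms: none
Why: γ-Alkylation of a β-diketone dianion: after the central proton, the second equivalent of base removes a proton from the ring methylene C5 and not from the hindered isopropyl methine, and this more basic terminus is alkylated by prenyl bromide; the new centre is enolised again in step 13.

Step 8
Reactants: 15 2-methylidenepropane-1,3-diol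
Product: 16 2-{[(4-methoxyphenyl)methoxy]methyl}prop-2-en-1-ol
Conditions: NaH (1 equiv), THF, 0 °C; then 4-methoxybenzyl chloride, Bu4NI (cat.), 0 °C → rt
Reagents that add atoms: 4-methoxybenzyl chloride, COc1ccc(CCl)cc1
Why: Williamson ether synthesis on the mono-alkoxide of a symmetrical diol, which should give mainly the mono-ether when one equivalent of base is used.

Step 9
Reactants: 16 2-{[(4-methoxyphenyl)methoxy]methyl}prop-2-en-1-ol
Product: 17 [(2S)-2-{[(4-methoxyphenyl)methoxy]methyl}oxiran-2-yl]methanol
Conditions: Ti(OiPr)4 (10 mol%), L-(+)-diethyl tartrate (12 mol%), tBuOOH, 4 Å MS, CH2Cl2, −20 °C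
Reagents that add atoms: tert-butyl hydroperoxide, CC(C)(C)OO
Why: Sharpless asymmetric epoxidation of a 2-substituted allylic alcohol: the titanium L-(+)-tartrate complex delivers oxygen to one face of the 1,1-disubstituted alkene, which should give the S epoxide and so fixes the future C3 centre.

Step 10
Reactants: 17 [(2S)-2-{[(4-methoxyphenyl)methoxy]methyl}oxiran-2-yl]methanol; 18 (2-methylprop-1-en-1-yl)magnesium bromide
Product: 19 (2R)-2-{[(4-methoxyphenyl)methoxy]methyl}-5-methylhex-4-ene-1,2-diol
Conditions: 18 (3 equiv), CuI (10 mol%), THF, −30 → 0 °C; aqueous work-up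
Reagents that add atoms: none
Why: Copper-catalysed opening of a 2,2-disubstituted epoxide by a Grignard reagent at its unsubstituted carbon, which completes the prenyl group without touching the quaternary carbinol centre.

Step 11
Reactants: 19 (2R)-2-{[(4-methoxyphenyl)methoxy]methyl}-5-methylhex-4-ene-1,2-diol
Product: 20 triethyl{[(2S)-2-{[(4-methoxyphenyl)methoxy]methyl}-5-methyl-2-[(triethylsilyl)oxy]hex-4-en-1-yl]oxy}silane
Conditions: Et3SiOTf (2.5 equiv), 2,6-lutidine, CH2Cl2, −78 → 0 °C
Reagents that add atoms: triethylsilyl trifluoromethanesulfonate, CC[Si](CC)(CC)OS(=O)(=O)C(F)(F)F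
Why: Silylation with a silyl triflate, which is reactive enough to cap the tertiary as well as the primary hydroxyl group.

Step 12
Reactants: 20 triethyl{[(2S)-2-{[(4-methoxyphenyl)methoxy]methyl}-5-methyl-2-[(triethylsilyl)oxy]hex-4-en-1-yl]oxy}silane
Product: 21 (2S)-2-{[(4-methoxyphenyl)methoxy]methyl}-5-methyl-2-[(triethylsilyl)oxy]hex-4-enal
Conditions: (COCl)2, DMSO, CH2Cl2, −78 → −40 °C; then Et3N, −78 → 0 °C
Reagents that add atoms: none
Why: Swern oxidation carried out directly on a primary triethylsilyl ether, which the chlorosulfonium reagent cleaves and oxidises while the tertiary silyl ether, the PMB ether and the alkene are left alone, so that the α-silyloxy aldehyde without α-hydrogen is reached in one operation.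

Step 13
Reactants: 14 (3R,4S)-3-methyl-3-(4-methylpent-3-en-1-yl)-4,6-bis(3-methylbut-2-en-1-yl)-2-(2-methylpropanoyl)cyclohexan-1-one; 21 (2S)-2-{[(4-methoxyphenyl)methoxy]methyl}-5-methyl-2-[(triethylsilyl)oxy]hex-4-enal
Product: 22 C5 aldol adduct (β-diketone with the C4 carbinol side chain on the quaternary ring carbon C5)
Conditions: LiN(iPr)2 (2.2 equiv), THF, −78 → 0 °C; then 21, −78 °C; AcOH, −78 °C
Reagents that add atoms: none
Why: γ-Aldol addition of a β-diketone dianion to an aldehyde that cannot enolise: the second deprotonation again takes place at ring C5, since an enolate at the isopropyl carbon would press a methyl group against the quaternary C8, and the aldehyde should add to C5 on the face trans to the C7 prenyl group, which makes the quaternary centre with the new chain cis to homoprenyl and the two ring prenyl groups cis to each other.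

Step 14
Reactants: 22 C5 aldol adduct
Product: 23 triketone (ring ketone C9, side-chain ketone C4, isobutyryl on C1)
Conditions: Dess–Martin periodinane, CH2Cl2, rt
Reagents that add atoms: none
Why: Dess–Martin oxidation of the hindered carbinol under neutral conditions, which removes the carbinol mixture and gives a 1,3-diketone (C9/C4) that cannot enolise at C5.

Step 15
Reactants: 23 triketone
Product: 24 C1-bromo triketone
Conditions: NBS (1.05 equiv), CH2Cl2, 0 °C
Reagents that add atoms: N-bromosuccinimide, O=C1CCC(=O)N1Br
Why: Electrophilic α-bromination of a β-diketone through its enol, which is far more nucleophilic than the trisubstituted alkenes, so that bromine is placed at C1 with no question of regiochemistry.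

Step 16
Reactants: 24 C1-bromo triketone
Product: 26 bromo keto lactone PMB ether (furan-2,4-dione), via tertiary alcohol 25 (not isolated)
Conditions: Bu4NF, AcOH (1:1), THF, 0 °C → rt
Reagents that add atoms: none
Why: Retro-Claisen ring opening with lactonisation: the C3 hydroxyl freed by buffered fluoride adds to the C9 ketone through a five-membered ring and the adduct expels C1 as a carbanion stabilised by bromine and the isobutyryl group, which acetic acid protonates, so that the furan-2,4-dione carries the C2 carbon and the C6 chain cis as fixed by the C3 and C5 centres already present.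

Step 17
Reactants: 26 bromo keto lactone PMB ether
Product: 27 bromo keto lactone primary alcohol
Conditions: DDQ, CH2Cl2/pH 7 buffer, 0 °C
Reagents that add atoms: none
Why: Oxidative cleavage of a 4-methoxybenzyl ether by DDQ under buffered neutral conditions that the α-bromo ketone, the lactone and the alkenes should survive.

Step 18
Reactants: 27 bromo keto lactone primary alcohol
Product: 28 bromo keto aldehyde lactone
Conditions: Dess–Martin periodinane, CH2Cl2, 0 °C → rt
Reagents that add atoms: none
Why: Dess–Martin oxidation of a neopentyl primary alcohol to the aldehyde without base, as required for a formyl group on a quaternary carbon flanked by a ketone and an acyloxy group, which nucleophiles would remove.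

Step 19
Reactants: 28 bromo keto aldehyde lactone
Product: 29 bicyclic β-hydroxy ketone
Conditions: 28 in THF added slowly (final 0.005 M) to SmI2 (2.5 equiv, 0.1 M in THF), −78 °C; then pH 7 buffer, −78 °C
Reagents that add atoms: none
Why: Two single-electron transfers from divalent samarium cleave the C1–Br bond of the α-bromo ketone and give an enolate of trivalent samarium fixed at C1, which adds to the C2 aldehyde through a chelated cyclic transition state; this is the intramolecular samarium Reformatsky (samarium enolate aldol) reaction known for eight- and nine-membered carbocycles. The ring C1–C8 closes in the 8-(enolexo)-exo-trig mode, helped by the furan-2,4-dione, which holds the formyl group on C3 and the C6 chain on C5 on the same face. The new centres C1 and C2 are not controlled and need not be, since C2 is oxidised in step 20 and C1 then epimerises. The C–Br bond must be reduced before the aldehyde or the α-acyloxy ketone, which its much easier reduction at −78 °C without proton source or additive should secure. The enolate must take the aldehyde and not the C4 ketone or the lactone carbonyl C9 (both six-membered closures), which the higher electrophilicity of the aldehyde, the two quaternary carbons beside C4 and the low reactivity of samarium enolates towards esters at −78 °C should secure. The cold quench keeps the aldolate from retro-aldol cleavage and from re-closure onto C9.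

Step 20
Reactants: 29 bicyclic β-hydroxy ketone
Product: 30 CNP0121153.1 (target)
Conditions: Dess–Martin periodinane, CH2Cl2, rt; then silica gel
Reagents that add atoms: none
Why: Dess–Martin oxidation of the β-hydroxy ketone to the 1,3-diketone; C1, now between two ketones, should equilibrate through the enol on silica gel to the 1R configuration of the target.

**Compound list**

1 | 5-methylhex-4-enal | CC(C)=CCCC=O | starting material
2 | but-3-en-2-one (methyl vinyl ketone) | CC(=O)C=C | starting material
3 | (2R)-2-(3-methylbut-2-en-1-yl)-5-oxohexanal | O=C[C@@H](CC=C(C)C)CCC(C)=O | intermediate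
4 | (4R)-3-hydroxy-4-(3-methylbut-2-en-1-yl)cyclohexan-1-one, carbinol epimers (not isolated) | O=C1CC(O)[C@@H](CC=C(C)C)CC1 | intermediate
5 | (4R)-4-(3-methylbut-2-en-1-yl)cyclohex-2-en-1-one | O=C1C=C[C@@H](CC=C(C)C)CC1 | intermediate
6 | trimethyl{[(3R,4R)-3-methyl-4-(3-methylbut-2-en-1-yl)cyclohex-1-en-1-yl]oxy}silane (methyl trans to prenyl) | C[Si](C)(C)OC1=C[C@H](C)[C@@H](CC=C(C)C)CC1 | intermediate
7 | (4R)-3-methyl-4-(3-methylbut-2-en-1-yl)cyclohex-2-en-1-one | O=C1C=C(C)[C@@H](CC=C(C)C)CC1 | intermediate
8 | 5-bromo-2-methylpent-2-ene | CC(C)=CCCBr | starting material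
9 | (4-methylpent-3-en-1-yl)magnesium bromide (not isolated) | CC(C)=CCC[Mg]Br | intermediate
10 | 2-methylpropanal (isobutyraldehyde) | CC(C)C=O | starting material
11 | (3R,4R)-2-(1-hydroxy-2-methylpropyl)-3-methyl-3-(4-methylpent-3-en-1-yl)-4-(3-methylbut-2-en-1-yl)cyclohexan-1-one; homoprenyl trans to prenyl; epimers at C2 and at the carbinol | O=C1C(C(O)C(C)C)[C@](C)(CCC=C(C)C)[C@@H](CC=C(C)C)CC1 | intermediate
12 | (3R,4R)-3-methyl-3-(4-methylpent-3-en-1-yl)-4-(3-methylbut-2-en-1-yl)-2-(2-methylpropanoyl)cyclohexan-1-one; β-diketone, C2 not defined | O=C1C(C(=O)C(C)C)[C@](C)(CCC=C(C)C)[C@@H](CC=C(C)C)CC1 | intermediate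
13 | 1-bromo-3-methylbut-2-ene (prenyl bromide) | CC(C)=CCBr | starting material
14 | (3R,4S)-3-methyl-3-(4-methylpent-3-en-1-yl)-4,6-bis(3-methylbut-2-en-1-yl)-2-(2-methylpropanoyl)cyclohexan-1-one; C2 and C6 not defined | O=C1C(C(=O)C(C)C)[C@](C)(CCC=C(C)C)[C@@H](CC=C(C)C)CC1CC=C(C)C | intermediate
15 | 2-methylidenepropane-1,3-diol | C=C(CO)CO | starting material
16 | 2-{[(4-methoxyphenyl)methoxy]methyl}prop-2-en-1-ol | C=C(CO)COCc1ccc(OC)cc1 | intermediate
17 | [(2S)-2-{[(4-methoxyphenyl)methoxy]methyl}oxiran-2-yl]methanol | OC[C@@]1(COCc2ccc(OC)cc2)CO1 | intermediate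
18 | (2-methylprop-1-en-1-yl)magnesium bromide (commercial THF solution) | CC(C)=C[Mg]Br | starting material
19 | (2R)-2-{[(4-methoxyphenyl)methoxy]methyl}-5-methylhex-4-ene-1,2-diol | OC[C@@](O)(COCc1ccc(OC)cc1)CC=C(C)C | intermediate
20 | triethyl{[(2S)-2-{[(4-methoxyphenyl)methoxy]methyl}-5-methyl-2-[(triethylsilyl)oxy]hex-4-en-1-yl]oxy}silane | CC[Si](CC)(CC)OC[C@@](O[Si](CC)(CC)CC)(COCc1ccc(OC)cc1)CC=C(C)C | intermediate
21 | (2S)-2-{[(4-methoxyphenyl)methoxy]methyl}-5-methyl-2-[(triethylsilyl)oxy]hex-4-enal | O=C[C@@](O[Si](CC)(CC)CC)(COCc1ccc(OC)cc1)CC=C(C)C | intermediate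
22 | 6-[(2S)-1-hydroxy-2-{[(4-methoxyphenyl)methoxy]methyl}-5-methyl-2-[(triethylsilyl)oxy]hex-4-en-1-yl]-3-methyl-3-(4-methylpent-3-en-1-yl)-4,6-bis(3-methylbut-2-en-1-yl)-2-(2-methylpropanoyl)cyclohexan-1-one; side chain on ring C6 trans to the C4 prenyl group (ring prenyl groups cis), ring C3 and C4 as in 14; carbinol and C2 not defined | O=C1C(C(=O)C(C)C)[C@](C)(CCC=C(C)C)[C@@H](CC=C(C)C)C[C@]1(CC=C(C)C)C(O)[C@](CC=C(C)C)(COCc1ccc(OC)cc1)O[Si](CC)(CC)CC | intermediate
23 | 6-[(2S)-2-{[(4-methoxyphenyl)methoxy]methyl}-5-methyl-2-[(triethylsilyl)oxy]hex-4-enoyl]-3-methyl-3-(4-methylpent-3-en-1-yl)-4,6-bis(3-methylbut-2-en-1-yl)-2-(2-methylpropanoyl)cyclohexan-1-one; configuration as in 22, C2 not defined | O=C1C(C(=O)C(C)C)[C@](C)(CCC=C(C)C)[C@@H](CC=C(C)C)C[C@]1(CC=C(C)C)C(=O)[C@](CC=C(C)C)(COCc1ccc(OC)cc1)O[Si](CC)(CC)CC | intermediate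
24 | 2-bromo derivative of 23 (bromine on the ring carbon that carries the 2-methylpropanoyl group, plan C1; that centre not defined) | O=C1C(Br)(C(=O)C(C)C)[C@](C)(CCC=C(C)C)[C@@H](CC=C(C)C)C[C@]1(CC=C(C)C)C(=O)[C@](CC=C(C)C)(COCc1ccc(OC)cc1)O[Si](CC)(CC)CC | intermediate
25 | 24 without the triethylsilyl group (free tertiary alcohol at plan C3; not isolated) | O=C1C(Br)(C(=O)C(C)C)[C@](C)(CCC=C(C)C)[C@@H](CC=C(C)C)C[C@]1(CC=C(C)C)C(=O)[C@](CC=C(C)C)(COCc1ccc(OC)cc1)O | intermediate
26 | furan-2,4-dione O–C3–C4(=O)–C5–C9(=O), plan numbering (3S,5R,7S,8R): C3 carries prenyl and CH2O-(4-methoxybenzyl); C5 carries prenyl and the chain C6H2–C7H(prenyl)–C8(CH3)(4-methylpent-3-enyl)–C1HBr–CO–CH(CH3)2; C1 epimers | CC(C)=CCC[C@@](C)(C(Br)C(=O)C(C)C)[C@@H](CC=C(C)C)C[C@@]1(CC=C(C)C)C(=O)O[C@@](CC=C(C)C)(COCc2ccc(OC)cc2)C1=O | intermediate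
27 | as 26 with CH2OH on C3 (3S,5R,7S,8R; C1 epimers) | CC(C)=CCC[C@@](C)(C(Br)C(=O)C(C)C)[C@@H](CC=C(C)C)C[C@@]1(CC=C(C)C)C(=O)O[C@@](CC=C(C)C)(CO)C1=O | intermediate
28 | as 26 with CHO on C3: bromo keto aldehyde lactone (3S,5R,7S,8R; C1 epimers) | CC(C)=CCC[C@@](C)(C(Br)C(=O)C(C)C)[C@@H](CC=C(C)C)C[C@@]1(CC=C(C)C)C(=O)O[C@@](CC=C(C)C)(C=O)C1=O | intermediate
29 | bicyclic β-hydroxy ketone: eight-membered ring C1–C8 bridged by the lactone, C2 carbinol, isobutyryl on C1 (3S,5R,7S,8R; C1 and C2 epimers) | CC(C)=CCC[C@]1(C)[C@@H](CC=C(C)C)C[C@@]2(CC=C(C)C)C(=O)O[C@@](CC=C(C)C)(C(O)C1C(=O)C(C)C)C2=O | intermediate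
30 | CNP0121153.1, (1R,3S,5R,7S,8R) in plan numbering | CC(C)=CCC[C@]1(C)[C@@H](CC=C(C)C)C[C@@]2(CC=C(C)C)C(=O)O[C@@](CC=C(C)C)(C(=O)[C@H]1C(=O)C(C)C)C2=O | target

**Count and risks**

Total steps: 20. Longest linear sequence: 15 (steps 1–7 and 13–20); the side-chain aldehyde 21 takes 5 steps (8–12).

Step 19 (eight-membered closure). What may go wrong: the samarium enolate may cyclise onto the lactone carbonyl C9 (a six-membered Claisen-type closure that gives back the cyclohexanedione), or the formyl group may be reduced or lost before the C–C bond forms. Fallback, a ring expansion in place of the direct closure: it sets out from triketone 23. DDQ cleaves the PMB ether to the primary alcohol F1, and Dess–Martin oxidation gives the keto aldehyde F2. With Et3N in CH2Cl2 the β-diketone carbon C1 adds to the C2 aldehyde in a six-membered intramolecular aldol reaction to give the bicyclo[3.3.1]nonane aldol F3, and a second Dess–Martin oxidation gives the bicyclic tetraketone F4. Bu4NF/AcOH then frees the C3 hydroxyl, which adds across the ring to the C9 ketone and breaks the C9–C1 bond by retro-Claisen fragmentation, C1 leaving as a β-diketone enolate. This turns the six-membered ring into the eight-membered one and returns to the route at 30.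

Step 13 (quaternary C5). What may go wrong: the second deprotonation may take place at the isopropyl carbon, the crowded dianion may fail to add to the hindered aldehyde, or it may add on the wrong face. Fallback, a Lewis-acid aldol of an isolated dienol ether: it sets out from 14, which Me3SiOTf/Et3N converts under equilibrating conditions into the bis(trimethylsilyl) dienol ether F5. A BF3·OEt2-promoted vinylogous Mukaiyama aldol addition of F5 to aldehyde 21 at −78 °C forms the C5–C4 bond at the ring terminus and, after aqueous work-up, returns to the route at 22.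

Step 16 (ring opening with bromine in place). What may go wrong: loss of bromine by halophilic attack or Favorskii-type rearrangement while fluoride and alkoxide are present, or cleavage of the isobutyryl group. Fallback, opening before bromination: it sets out from triketone 23, which with Bu4NF/AcOH lactonises by the same retro-Claisen cleavage to the bromine-free keto lactone F6. LiN(iPr)2 in the presence of Me3SiCl at −78 °C (internal quench, so that the enolate cannot re-close onto C9) gives the less substituted silyl enol ether F7 at the C1 methylene. NBS then brominates F7 at C1 and returns to the route at 26.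

**Further compounds**

F1 | step 19 | primary alcohol from 23 (PMB ether cleaved; triethylsilyl ether kept) | O=C1C(C(=O)C(C)C)[C@](C)(CCC=C(C)C)[C@@H](CC=C(C)C)C[C@]1(CC=C(C)C)C(=O)[C@](CC=C(C)C)(CO)O[Si](CC)(CC)CC
F2 | step 19 | keto aldehyde (formyl group on C3 of the triketone) | O=C1C(C(=O)C(C)C)[C@](C)(CCC=C(C)C)[C@@H](CC=C(C)C)C[C@]1(CC=C(C)C)C(=O)[C@](CC=C(C)C)(C=O)O[Si](CC)(CC)CC
F3 | step 19 | bicyclo[3.3.1]nonane aldol (C1–C2 bond formed, C2 carbinol epimers, C3 triethylsilyl ether) | CC(C)=CCC[C@]1(C)[C@@H](CC=C(C)C)C[C@]2(CC=C(C)C)C(=O)[C@@](CC=C(C)C)(O[Si](CC)(CC)CC)C(O)[C@@]1(C(=O)C(C)C)C2=O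
F4 | step 19 | bicyclo[3.3.1]nonane tetraketone (C2, C4, C9 ketones, isobutyryl on C1, C3 triethylsilyl ether) | CC(C)=CCC[C@]1(C)[C@@H](CC=C(C)C)C[C@]2(CC=C(C)C)C(=O)[C@@](CC=C(C)C)(O[Si](CC)(CC)CC)C(=O)[C@@]1(C(=O)C(C)C)C2=O
F5 | step 13 | bis(trimethylsilyl) dienol ether of 14 | C[Si](C)(C)OC1=C(CC=C(C)C)C[C@H](CC=C(C)C)[C@@](C)(CCC=C(C)C)C1=C(O[Si](C)(C)C)C(C)C
F6 | step 16 | bromine-free keto lactone PMB ether (26 with CH2 at C1) | CC(C)=CCC[C@@](C)(CC(=O)C(C)C)[C@@H](CC=C(C)C)C[C@@]1(CC=C(C)C)C(=O)O[C@@](CC=C(C)C)(COCc2ccc(OC)cc2)C1=O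
F7 | step 16 | trimethylsilyl enol ether of F6 at C1 | CC(C)=CCC[C@@](C)(C=C(O[Si](C)(C)C)C(C)C)[C@@H](CC=C(C)C)C[C@@]1(CC=C(C)C)C(=O)O[C@@](CC=C(C)C)(COCc2ccc(OC)cc2)C1=O
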